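The plan rests on forming the C3–C4 bond of ring A last in the bicycle, on a ring B that is (S)-carvone with its stereocentre serving as C5. The feature exploited is the quaternary carbon C4, which carries CH3 and C18H2–O next to C5: it maps onto an epoxidised isopropenyl group. Trivalent titanium opens that epoxide to the tertiary C4 radical, which closes ring A 6-endo onto the C3 terminus of a 2-(phenylsulfonyl)allyl arm (C1–C3) attached at C10. One operation therefore gives the trans-decalin, the C4 stereocentre and the free C18 hydroxyl. The precursor is the 6-methyl-6-sulfonylallyl carvone 8,9-epoxide, used as both epoxide epimers.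

Key step: step 4

Remark: labdane numbering (C1–C20) is used for bicyclic compounds and carvone numbering for monocyclic ones; C2, which bears the sulfonyl group from step 4 to step 11, is carried as an epimer mixture and drawn without configuration; 3-bromo-2-(phenylsulfonyl)prop-1-ene is taken as purchasable.

Step 1
Reactants: 1 (S)-carvone
Product: 3 6-methylcarvone (C6 epimer mixture), via carvone lithium dienolate 2 (not isolated)
Conditions: LiN(i-Pr)2, THF, −78 °C; MeI, −78 to 0 °C
Reagents that add atoms: iodomethane, CI
Why: Kinetic α′-deprotonation gives the cross-conjugated dienolate, which is C-methylated (enolate alkylation, SN2); the new C6 centre forms as an epimer mixture that is made planar again in step 2.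

Step 2
Reactants: 3 6-methylcarvone; 4 3-bromo-2-(phenylsulfonyl)prop-1-ene
Product: 6 6-methyl-6-[2-(phenylsulfonyl)allyl]carvone (sulfonylallyl trans to isopropenyl), via lithium enolate 5 (not isolated)
Conditions: LiN(i-Pr)2, THF, −78 °C; then 4, −78 to −40 °C
Reagents that add atoms: none
Why: The tetrasubstituted enolate is allylated by addition–elimination on the bromo vinyl sulfone (enolate alkylation, SN2′), and the electrophile enters the face opposite the adjacent isopropenyl group, which sets the quaternary centre (future C10) with the C1–C3 arm trans to the future C4 arm.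

Step 3
Reactants: 6 6-methyl-6-[2-(phenylsulfonyl)allyl]carvone
Product: 7 8,9-epoxide of 6 (both oxirane epimers)
Conditions: mCPBA, CH2Cl2, 0 °C
Reagents that add atoms: 3-chloroperoxybenzoic acid (mCPBA), OOC(=O)c1cccc(Cl)c1
Why: Prilezhaev epoxidation is chemoselective for the electron-rich isopropenyl alkene over the electron-poor enone and vinyl sulfone; the oxirane carbon forms without control, which is harmless because step 4 makes it planar.

Step 4
Reactants: 7 8,9-epoxide of 6
Product: 8 ring-A-closed hydroxy sulfone enone (trans-decalin; C4 with axial CH3 and equatorial C18H2OH; C2 epimers)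
Conditions: Cp2TiCl2 (2.5 equiv), Mn, THF, rt; this Cp2TiCl solution added slowly to 7 in THF, rt; then 1 M aq. HCl
Reagents that add atoms: none
Why: Single-electron transfer from Cp2TiCl (trivalent titanium) cleaves the C4–O bond of either epoxide epimer homolytically, so both give the same planar tertiary C4 radical with the titanium alkoxide on C18; this radical adds to the unsubstituted C3 terminus of the vinyl sulfone, and the resulting α-sulfonyl radical at C2 is reduced by a second Cp2TiCl and protonated on work-up. The closest known reaction type is the titanocene-mediated reductive epoxide opening followed by Giese-type radical cyclisation onto an electron-poor alkene. Ring A closes in the 6-endo-trig mode, because exo attack would have to occur at the sulfonyl-bearing C2 and would leave an unstabilised primary radical. The new stereocentre C4 is set in a chair transition state in which the bulky CH2O–TiCp2Cl group takes the equatorial site and the small CH3 the axial site, syn to the axial C10 methyl. The trans ring fusion follows from the trans-diequatorial placement of the C4 and C1 arms on ring B, fixed in step 2. The step needs chemoselectivity for the vinyl sulfone over the C9 carbonyl and over hydrogen loss from the radical, which the polarity match between the nucleophilic tertiary radical and the sulfone acceptor and a low standing concentration of trivalent titanium should secure.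

Step 5
Reactants: 8 ring-A-closed hydroxy sulfone enone
Product: 9 18-O-benzyl ether of 8
Conditions: BnOC(=NH)CCl3, TfOH (cat.), CH2Cl2–cyclohexane, 0 °C to rt
Reagents that add atoms: benzyl 2,2,2-trichloroacetimidate, N=C(OCc1ccccc1)C(Cl)(Cl)Cl
Why: Acid-catalysed O-benzylation with the trichloroacetimidate needs no base, so the enone and the acidic C2–H next to the sulfone are left alone and no stereocentre is touched.

Step 6
Reactants: 9 18-O-benzyl ether of 8
Product: 11 7,9(11)-diene (C7=C8 and exocyclic C9=C11H2), via C9 hydroxysilane 10 (not isolated)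
Conditions: Me3SiCH2Li, CeCl3, THF, −78 to 0 °C; then 1 M aq. H2SO4, THF, rt
Reagents that add atoms: (trimethylsilyl)methyllithium, [Li]C[Si](C)(C)C
Why: The weakly basic organocerium reagent adds 1,2 to the hindered C9 ketone and the β-hydroxysilane then loses Me3SiOH under acid (Peterson olefination), which places the new alkene regiospecifically at C9=C11 and leaves no new stereocentre.

Step 7
Reactants: 12 (R)-2-methylbutane-1,4-diol
Product: 13 (R)-2-methyl-4-[(triisopropylsilyl)oxy]butan-1-ol
Conditions: TIPSCl (1.0 equiv), imidazole, CH2Cl2, −20 to 0 °C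
Reagents that add atoms: chlorotriisopropylsilane, CC(C)[Si](Cl)(C(C)C)C(C)C
Why: Silylation with the bulky chlorosilane is sterically biased toward the unbranched C4 hydroxyl over the β-branched C1 hydroxyl (regioselective monoprotection), and the stereocentre is not involved.

Step 8
Reactants: 13 (R)-2-methyl-4-[(triisopropylsilyl)oxy]butan-1-ol
Product: 14 (R)-(4-bromo-3-methylbutoxy)triisopropylsilane
Conditions: CBr4, PPh3, CH2Cl2, 0 °C
Reagents that add atoms: tetrabromomethane, BrC(Br)(Br)Br
Why: The Appel reaction replaces the primary hydroxyl by bromide through SN2 at the CH2 group, so the neighbouring methyl-bearing stereocentre (future C13) is untouched.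

Step 9
Reactants: 11 7,9(11)-diene; 14 (R)-(4-bromo-3-methylbutoxy)triisopropylsilane
Product: 16 18-benzyloxy-2-(phenylsulfonyl)-15-(triisopropylsilyloxy)labd-7-ene, via C11 alkyl-9-BBN 15 (not isolated)
Conditions: 9-BBN-H, THF, 0 to 50 °C; then 14, Pd(OAc)2, PCy3, K3PO4·H2O, THF, rt to 40 °C
Reagents that add atoms: none
Why: 9-BBN places boron on the terminal C11 and hydrogen on C9 from the face opposite the axial C10 methyl (so H9 is trans to that methyl and the side chain equatorial), and the primary alkylborane is then joined to the primary bromide by an alkyl–alkyl Suzuki–Miyaura coupling (oxidative addition of C–Br to zerovalent palladium bearing PCy3, hydroxide-assisted transmetalation, reductive elimination).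

Step 10
Reactants: 16 18-benzyloxy-2-(phenylsulfonyl)-15-(triisopropylsilyloxy)labd-7-ene
Product: 17 7,8-epoxide of 16 (oxygen trans to the C10 methyl)
Conditions: mCPBA, CH2Cl2, 0 °C
Reagents that add atoms: 3-chloroperoxybenzoic acid (mCPBA), OOC(=O)c1cccc(Cl)c1
Why: Prilezhaev epoxidation of the only alkene occurs on the face away from the axial C10 methyl, which fixes the C8 oxygen trans to that methyl.

Step 11
Reactants: 17 7,8-epoxide of 16
Product: 18 15-O-TIPS-labdane-8,15,18-triol (free 8-OH and 18-OH)
Conditions: Li, EtNH2, THF, −10 to 0 °C; then NH4Cl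
Reagents that add atoms: none
Why: Solvated electrons (Benkeser-type dissolving-metal reduction) cleave the benzyl C–O bond, the C2–S bond and the less substituted C7–O bond of the epoxide, the last through the secondary carbanion so that the C8–O bond and its configuration are kept and the tertiary 8-OH results, while the aryl-free silyl ether is inert.

Step 12
Reactants: 18 15-O-TIPS-labdane-8,15,18-triol; 19 angelic acid
Product: 21 18-O-angeloyl-15-O-TIPS-labdane-8,15,18-triol, via angelic 2,4,6-trichlorobenzoic anhydride 20 (not isolated)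
Conditions: 19, 2,4,6-trichlorobenzoyl chloride, Et3N, toluene, rt; then 18, toluene, 80 °C
Reagents that add atoms: none
Why: Yamaguchi esterification through the mixed anhydride acylates only the primary C18 hydroxyl (the tertiary 8-OH is inert), and leaving out nucleophilic amine catalysts guards the Z-configured angelate against isomerisation to the tiglate.

Step 13
Reactants: 21 18-O-angeloyl-15-O-TIPS-labdane-8,15,18-triol
Product: 22 target CNP0150844.1
Conditions: HF·pyridine, pyridine, THF, 0 °C to rt
Reagents that add atoms: none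
Why: Fluoride-driven cleavage of the primary silyl ether under buffered, non-basic conditions frees the C15 hydroxyl without touching the angelate, the tertiary alcohol or any stereocentre.

Compound list
1 | (S)-carvone, (5S)-2-methyl-5-(prop-1-en-2-yl)cyclohex-2-en-1-one | CC1=CC[C@@H](CC1=O)C(C)=C | starting material
2 | carvone lithium dienolate (O–Li on C1; C1=C6 and C2=C3) | CC1=CC[C@@H](C=C1O[Li])C(C)=C | intermediate
3 | 6-methylcarvone, (5S)-2,6-dimethyl-5-(prop-1-en-2-yl)cyclohex-2-en-1-one, C6 epimer mixture | CC1=CC[C@@H](C(C)C1=O)C(C)=C | intermediate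
4 | 3-bromo-2-(phenylsulfonyl)prop-1-ene | C=C(CBr)S(=O)(=O)c1ccccc1 | starting material
5 | lithium enolate of 3 (O–Li on C1; tetrasubstituted C1=C6) | CC1=CC[C@@H](C(C)=C1O[Li])C(C)=C | intermediate
6 | (5R,6R)-2,6-dimethyl-6-[2-(phenylsulfonyl)prop-2-en-1-yl]-5-(prop-1-en-2-yl)cyclohex-2-en-1-one; sulfonylallyl trans and 6-CH3 cis to isopropenyl | CC1=CC[C@H](C(C)=C)[C@@](C)(CC(=C)S(=O)(=O)c2ccccc2)C1=O | intermediate
7 | (5S,6R)-2,6-dimethyl-5-(2-methyloxiran-2-yl)-6-[2-(phenylsulfonyl)prop-2-en-1-yl]cyclohex-2-en-1-one, both epimers at the oxirane carbon (key-step precursor) | CC1=CC[C@H](C2(C)CO2)[C@@](C)(CC(=C)S(=O)(=O)c3ccccc3)C1=O | intermediate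
8 | 5-(hydroxymethyl)-2,5,8a-trimethyl-7-(phenylsulfonyl)-4a,5,6,7,8,8a-hexahydronaphthalen-1(4H)-one; trans-decalin, C9 ketone, C7=C8, C4 with axial CH3 (cis to the C10 CH3) and equatorial CH2OH (C18), C2 epimers (key-step product) | OC[C@@]1(C)CC(S(=O)(=O)c2ccccc2)C[C@]3(C)[C@@H]1CC=C(C)C3=O | intermediate
9 | 18-O-benzyl ether of 8 | O(Cc4ccccc4)C[C@@]1(C)CC(S(=O)(=O)c2ccccc2)C[C@]3(C)[C@@H]1CC=C(C)C3=O | intermediate
10 | C9 hydroxysilane: 9-hydroxy-9-[(trimethylsilyl)methyl] adduct of 9, C9 configuration unassigned | O(Cc4ccccc4)C[C@@]1(C)CC(S(=O)(=O)c2ccccc2)C[C@]3(C)[C@@H]1CC=C(C)C3(O)C[Si](C)(C)C | intermediate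
11 | 7,9(11)-diene: C7=C8 kept, exocyclic C9=C11H2, 18-OBn, 2-SO2Ph | O(Cc4ccccc4)C[C@@]1(C)CC(S(=O)(=O)c2ccccc2)C[C@]3(C)[C@@H]1CC=C(C)C3=C | intermediate
12 | (R)-2-methylbutane-1,4-diol | OC[C@H](C)CCO | starting material
13 | (R)-2-methyl-4-[(triisopropylsilyl)oxy]butan-1-ol | OC[C@H](C)CCO[Si](C(C)C)(C(C)C)C(C)C | intermediate
14 | (R)-(4-bromo-3-methylbutoxy)triisopropylsilane | BrC[C@H](C)CCO[Si](C(C)C)(C(C)C)C(C)C | intermediate
15 | C11 alkyl-9-BBN: 9-BBN on C11, H9 trans to the C10 CH3, C7=C8 kept | O(Cc4ccccc4)C[C@@]1(C)CC(S(=O)(=O)c2ccccc2)C[C@]3(C)[C@@H]1CC=C(C)[C@H]3CB5C6CCCC5CCC6 | intermediate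
16 | 18-benzyloxy-2-(phenylsulfonyl)-15-(triisopropylsilyloxy)labd-7-ene; ring stereocentres as in the target, 13S, C2 epimers | O(Cc4ccccc4)C[C@@]1(C)CC(S(=O)(=O)c2ccccc2)C[C@]3(C)[C@@H]1CC=C(C)[C@H]3CC[C@H](C)CCO[Si](C(C)C)(C(C)C)C(C)C | intermediate
17 | 7,8-epoxide of 16, epoxide oxygen trans to the C10 CH3 | O(Cc4ccccc4)C[C@@]1(C)CC(S(=O)(=O)c2ccccc2)C[C@]3(C)[C@@H]1C[C@@H]5O[C@]5(C)[C@H]3CC[C@H](C)CCO[Si](C(C)C)(C(C)C)C(C)C | intermediate
18 | (4S,5S,8S,9S,10R,13S)-15-(triisopropylsilyloxy)labdane-8,18-diol | OC[C@@]1(C)CCC[C@]2(C)[C@@H]1CC[C@](C)(O)[C@H]2CC[C@H](C)CCO[Si](C(C)C)(C(C)C)C(C)C | intermediate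
19 | angelic acid, (Z)-2-methylbut-2-enoic acid | C/C=C(/C)C(O)=O | starting material
20 | angelic 2,4,6-trichlorobenzoic anhydride | C/C=C(/C)C(=O)OC(=O)c1c(Cl)cc(Cl)cc1Cl | intermediate
21 | (4S,5S,8S,9S,10R,13S)-8-hydroxy-15-(triisopropylsilyloxy)labdan-18-yl (Z)-2-methylbut-2-enoate | C/C=C(/C)C(=O)OC[C@@]1(C)CCC[C@]2(C)[C@@H]1CC[C@](C)(O)[C@H]2CC[C@H](C)CCO[Si](C(C)C)(C(C)C)C(C)C | intermediate
22 | CNP0150844.1, (4S,5S,8S,9S,10R,13S)-8,15-dihydroxylabdan-18-yl (Z)-2-methylbut-2-enoate | C/C=C(/C)C(=O)OC[C@@]1(C)CCC[C@]2(C)[C@@H]1CC[C@](C)(O)[C@H]2CC[C@H](C)CCO | target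

Total step count: 13 (11 on the main line, 2 for the side-chain bromide). Longest linear sequence: 11 steps (steps 1–6 and 9–13).

Steps most likely to fail

Step 4. The tertiary C4 radical may be intercepted before it reaches C3. It can be captured by a second trivalent titanium centre and lose a β-hydrogen, or be drawn onto the titanium-bound C9 carbonyl. The equatorial preference of the titanium-bound CH2O group may also be too small, which would give poor facial selectivity at C4. The fallback generates the same C4 radical without titanium, by metal-hydride hydrogen-atom transfer, and forms the same C3–C4 bond. It sets out from 6 and returns at 8. Ene-type chlorination of the isopropenyl group of 6 (Ca(OCl)2, solid CO2, CH2Cl2–H2O, 0 °C) should give the allylic chloride F1. KOAc in DMF should then displace chloride to give the allylic acetate F2. Fe(acac)3 and PhSiH3 in EtOH at 60 °C transfer a hydrogen atom to the terminal CH2 of the 2-(acetoxymethyl)allyl unit; the tertiary C4 radical closes ring A 6-endo onto the vinyl sulfone and should give the bicyclic 18-acetate F3. Methanolysis (K2CO3, MeOH) then gives 8.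

Step 9. Both coupling partners are β-branched, so oxidative addition and transmetalation may be slow enough for β-hydride elimination and protodeboronation to take over. The fallback replaces the cross-coupling by olefination and selective saturation. It sets out from 11 (and from 14 for the side chain) and returns at 16. Hydroboration of 11 as before to 15, followed by oxidation with NaBO3·4H2O, should give the homoallylic C11 alcohol F4. Dess–Martin periodinane buffered with NaHCO3 should give the C11 aldehyde F5. Bromide 14 heated with PPh3 in MeCN gives the phosphonium bromide F6. Its ylide (NaN(SiMe3)2, THF, −78 °C) reacts with F5 in a Wittig reaction to give the C11=C12 Z-alkene F7. Diimide (2-nitrobenzenesulfonylhydrazide, Et3N, CH2Cl2) should saturate only this disubstituted alkene and deliver 16.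

Step 11. Reductive cleavage of the hindered trisubstituted epoxide may lag behind the other two cleavages or take the other regiochemical course. The silyl ether may also be lost in the strongly basic amide medium. The fallback installs the C8 hydroxyl by radical hydration and uses a milder reduction. It sets out from 16, bypasses 17 and returns at 18. Mukaiyama hydration of the C7=C8 alkene (Mn(dpm)3, PhSiH3, O2, i-PrOH, 0 °C to rt; then PPh3) passes through the tertiary C8 radical. O2 should capture it on the face away from the axial C10 methyl and give the tertiary alcohol F8. Li in liquid NH3–THF at −78 °C then removes only the benzyl ether and the sulfonyl group to give 18.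

Further compounds
F1 | step 4 | allylic chloride: 6 with the isopropenyl CH3 replaced by CH2Cl (3-chloroprop-1-en-2-yl group on C5) | CC1=CC[C@H](C(=C)CCl)[C@@](C)(CC(=C)S(=O)(=O)c2ccccc2)C1=O
F2 | step 4 | allylic acetate: 3-acetoxyprop-1-en-2-yl analogue of F1 | CC1=CC[C@H](C(=C)COC(C)=O)[C@@](C)(CC(=C)S(=O)(=O)c2ccccc2)C1=O
F3 | step 4 | bicyclic 18-acetate: O-acetyl derivative of 8 | CC(=O)OC[C@@]1(C)CC(S(=O)(=O)c2ccccc2)C[C@]3(C)[C@@H]1CC=C(C)C3=O
F4 | step 9 | homoallylic C11 alcohol: 9-CH2OH (H9 trans to the C10 CH3), C7=C8, 18-OBn, 2-SO2Ph | O(Cc4ccccc4)C[C@@]1(C)CC(S(=O)(=O)c2ccccc2)C[C@]3(C)[C@@H]1CC=C(C)[C@H]3CO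
F5 | step 9 | C11 aldehyde: 9-CHO analogue of F4 | O(Cc4ccccc4)C[C@@]1(C)CC(S(=O)(=O)c2ccccc2)C[C@]3(C)[C@@H]1CC=C(C)[C@H]3C=O
F6 | step 9 | phosphonium bromide: (R)-[2-methyl-4-(triisopropylsilyloxy)butyl]triphenylphosphonium bromide | c1ccccc1[P+](c2ccccc2)(c3ccccc3)C[C@H](C)CCO[Si](C(C)C)(C(C)C)C(C)C.[Br-]
F7 | step 9 | C11=C12 Z-alkene: 11,12-didehydro analogue of 16 | O(Cc4ccccc4)C[C@@]1(C)CC(S(=O)(=O)c2ccccc2)C[C@]3(C)[C@@H]1CC=C(C)[C@H]3/C=C\[C@H](C)CCO[Si](C(C)C)(C(C)C)C(C)C
F8 | step 11 | tertiary alcohol: 8-hydroxy (trans to the C10 CH3) 18-OBn 2-SO2Ph 15-OTIPS labdane | O(Cc4ccccc4)C[C@@]1(C)CC(S(=O)(=O)c2ccccc2)C[C@]3(C)[C@@H]1CC[C@](C)(O)[C@H]3CC[C@H](C)CCO[Si](C(C)C)(C(C)C)C(C)C
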